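**Plan**

- Locants: unit 1 is the 7-methoxyflavone half (plain and single-primed locants); unit 2 is the apigenin half attached through C6'' (double- and triple-primed locants).
- Main cut: after the O-protecting groups, one operation cuts C8a–O1, C4a–C4 and O1–C2 of unit 1. Ring A of unit 1 carries O1 (on C8a) and the C4 carbonyl (on C4a) on neighbouring carbons, with the C5 oxygen next to C4a; an oxygen-flanked aryne delivers exactly this pattern when it takes up a carboxylic acid across its triple bond.
- Further cuts: the two side-chain carbons at C1' (CO2, then the alkyne carbon from an aldehyde) and the C3'–C6'' biaryl bond (Suzuki coupling of a 6-iodoapigenin ether with a formylarylboronate).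
- Forward: unit 2 arrives complete as apigenin and is iodinated at C6''; ring B of unit 1 is attached; the side chain is grown to the arylpropiolic acid; ring A of unit 1 is then delivered as the aryne and the pyranone ring C closes in the same flask; BCl3 finally frees five hydroxyls and leaves the 7-methyl ether.
- Stereochemistry: the target has no stereocentre; the C3'–C6'' axis is undefined in the target and is carried as it forms.

Key step: step 12

Assumption: O5'' is capped as a methyl ether rather than an isopropyl ether, because it lies between the carbonyl and the iodine and is later removed by the same chelation-assisted cleavage as O5; apigenin is taken as a commercial starting material.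

**Route**

Step 1
Reactants: 1 apigenin (5,7-dihydroxy-2-(4-hydroxyphenyl)-4H-chromen-4-one)
Product: 2 5-hydroxy-7-isopropoxy-2-(4-isopropoxyphenyl)-4H-chromen-4-one
Conditions: 2-bromopropane (2.4 equiv), K2CO3 (2.4 equiv), DMF, 60 °C
Reagents that add atoms: 2-bromopropane, CC(C)Br
Why: Williamson etherification in which the 5-hydroxyl, hydrogen-bonded to the C4 carbonyl and the least acidic of the three, should stay free while O7 and O4' are alkylated.

Step 2
Reactants: 2 5-hydroxy-7-isopropoxy-2-(4-isopropoxyphenyl)-4H-chromen-4-one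
Product: 3 5-hydroxy-6-iodo-7-isopropoxy-2-(4-isopropoxyphenyl)-4H-chromen-4-one
Conditions: BnMe3N·ICl2 (1.1 equiv), CaCO3, CH2Cl2/MeOH, rt
Reagents that add atoms: benzyltrimethylammonium dichloroiodate, C[N+](C)(C)Cc1ccccc1.Cl[I-]Cl
Why: electrophilic aromatic iodination, which for 5-hydroxy-7-alkoxyflavones with this reagent is known to go ortho to the free phenol at C6 rather than at C8.

Step 3
Reactants: 3 5-hydroxy-6-iodo-7-isopropoxy-2-(4-isopropoxyphenyl)-4H-chromen-4-one
Product: 4 6-iodo-7-isopropoxy-2-(4-isopropoxyphenyl)-5-methoxy-4H-chromen-4-one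
Conditions: MeI, K2CO3, DMF, 50 °C
Reagents that add atoms: iodomethane, CI
Why: Williamson etherification of the chelated phenol with the smallest electrophile, which should still reach an oxygen flanked by the carbonyl and iodine.

Step 4
Reactants: 5 3-bromo-4-hydroxybenzaldehyde
Product: 6 3-bromo-4-isopropoxybenzaldehyde
Conditions: 2-bromopropane, K2CO3, DMF, 70 °C
Reagents that add atoms: 2-bromopropane, CC(C)Br
Why: Williamson etherification of an acidic para-formyl phenol, a routine alkylation.

Step 5
Reactants: 6 3-bromo-4-isopropoxybenzaldehyde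
Product: 7 4-isopropoxy-3-(4,4,5,5-tetramethyl-1,3,2-dioxaborolan-2-yl)benzaldehyde
Conditions: B2pin2, Pd(dppf)Cl2 (3 mol %), KOAc, 1,4-dioxane, 90 °C
Reagents that add atoms: bis(pinacolato)diboron, CC1(C)OB(OC1(C)C)B1OC(C)(C)C(C)(C)O1
Why: Miyaura borylation, which tolerates the aldehyde and, with the weak acetate base, should not go on to biaryl homocoupling.

Step 6
Reactants: 4 6-iodo-7-isopropoxy-2-(4-isopropoxyphenyl)-5-methoxy-4H-chromen-4-one; 7 4-isopropoxy-3-(4,4,5,5-tetramethyl-1,3,2-dioxaborolan-2-yl)benzaldehyde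
Product: 8 4-isopropoxy-3-[7-isopropoxy-2-(4-isopropoxyphenyl)-5-methoxy-4-oxo-4H-chromen-6-yl]benzaldehyde
Conditions: Pd(OAc)2 (5 mol %), SPhos (10 mol %), K3PO4, toluene/H2O, 90 °C
Reagents that add atoms: none
Why: Suzuki–Miyaura coupling with a dialkylbiarylphosphine ligand suited to tri-ortho-substituted biaryls, with the hindered carbon as the iodide and the less hindered one as the boronate, under a phosphate base that spares the aldehyde and the pyranone.

Step 7
Reactants: 8 4-isopropoxy-3-[7-isopropoxy-2-(4-isopropoxyphenyl)-5-methoxy-4-oxo-4H-chromen-6-yl]benzaldehyde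
Product: 9 6-(5-ethynyl-2-isopropoxyphenyl)-7-isopropoxy-2-(4-isopropoxyphenyl)-5-methoxy-4H-chromen-4-one
Conditions: dimethyl (1-diazo-2-oxopropyl)phosphonate, K2CO3, MeOH/THF, 0 °C to rt
Reagents that add atoms: dimethyl (1-diazo-2-oxopropyl)phosphonate, COP(=O)(OC)C(=[N+]=[N-])C(C)=O
Why: Seyferth–Gilbert homologation in its Ohira–Bestmann form, which converts a non-enolisable aryl aldehyde to the terminal alkyne under carbonate in methanol and should leave the vinylogous-ester carbonyl of the flavone alone.

Step 8
Reactants: 9 6-(5-ethynyl-2-isopropoxyphenyl)-7-isopropoxy-2-(4-isopropoxyphenyl)-5-methoxy-4H-chromen-4-one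
Product: 10 3-{4-isopropoxy-3-[7-isopropoxy-2-(4-isopropoxyphenyl)-5-methoxy-4-oxo-4H-chromen-6-yl]phenyl}prop-2-ynoic acid
Conditions: CO2 (1 atm), AgI (2 mol %), Cs2CO3 (1.5 equiv), DMF, 50 °C; then 1 M HCl, 0 °C
Reagents that add atoms: carbon dioxide, O=C=O
Why: silver-catalysed C–H carboxylation of a terminal alkyne, in which the silver acetylide takes up CO2 and the cesium propiolate is acidified cold so that the acid should be isolated without decarboxylation.

Step 9
Reactants: 11 3,5-dimethoxyphenol
Product: 12 3,5-dimethoxyphenyl N-isopropylcarbamate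
Conditions: isopropyl isocyanate, Et3N (cat.), CH2Cl2, rt
Reagents that add atoms: isopropyl isocyanate, CC(C)N=C=O
Why: base-catalysed carbamoylation of the phenol, which installs a strong ortho-directing group that can later be removed with mild base.

Step 10
Reactants: 12 3,5-dimethoxyphenyl N-isopropylcarbamate
Product: 15 3,5-dimethoxy-2-(trimethylsilyl)phenyl N-isopropylcarbamate, via N-silyl carbamate 13 (not isolated), via bis-silyl carbamate 14 (not isolated)
Conditions: TMSOTf, TMEDA, Et2O, 0 °C to rt; n-BuLi, TMEDA, −78 °C; TMSCl, −78 °C to rt; aq. NaHSO4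
Reagents that add atoms: chlorotrimethylsilane, C[Si](C)(C)Cl
Why: directed ortho-metalation of the carbamate protected in situ on nitrogen, in which lithiation should occur at C2 where the carbamate and a methoxy group cooperate rather than at C4 between two weaker methoxy directors, followed by C-silylation and loss of the N-silyl group on aqueous work-up.

Step 11
Reactants: 15 3,5-dimethoxy-2-(trimethylsilyl)phenyl N-isopropylcarbamate
Product: 17 3,5-dimethoxy-2-(trimethylsilyl)phenyl trifluoromethanesulfonate, via silylphenol 16 (not isolated)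
Conditions: DBU, Et2NH, MeCN, 40 °C; then PhNTf2, rt
Reagents that add atoms: N-phenylbis(trifluoromethanesulfonimide), O=S(=O)(N(c1ccccc1)S(=O)(=O)C(F)(F)F)C(F)(F)F
Why: E1cB cleavage of the N-monoalkyl carbamate to the phenoxide and isopropyl isocyanate (trapped by diethylamine), then O-triflation in the same flask with a mild triflyl donor that should leave the ortho C–Si bond intact.

Step 12
Reactants: 10 3-{4-isopropoxy-3-[7-isopropoxy-2-(4-isopropoxyphenyl)-5-methoxy-4-oxo-4H-chromen-6-yl]phenyl}prop-2-ynoic acid; 17 3,5-dimethoxy-2-(trimethylsilyl)phenyl trifluoromethanesulfonate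
Product: 20 5,7-dimethoxy-2-{4-isopropoxy-3-[7-isopropoxy-2-(4-isopropoxyphenyl)-5-methoxy-4-oxo-4H-chromen-6-yl]phenyl}-4H-chromen-4-one, via 3,5-dimethoxybenzyne 18 (not isolated), via ortho-hydroxyaryl ynone 19 (not isolated)
Conditions: CsF (4 equiv), 17 (1.5 equiv), THF, 125 °C, sealed tube
Reagents that add atoms: none
Why: Fluoride removes the silyl group of 17 and triflate leaves to give aryne 18; the cesium carboxylate of 10 adds through oxygen, the resulting aryl anion attacks the neighbouring ester carbonyl via a strained four-membered alkoxide, and opening of that ring (an anionic Fries-type acyl shift, net insertion of the aryne into the acid C–O bond) gives the phenoxide of ynone 19 with C8a–O1 and C4a–C4 in place. The closest known reaction is the insertion of arynes into the C–O bond of carboxylic acids, which with 3-arylpropiolic acids is known to continue to flavones. The phenoxide then closes the pyranone ring C of unit 1 by 6-endo-dig oxa-Michael addition to the alkyne carbon bearing ring B (O1–C2), and the vinyl anion is protonated by the hydrogen fluoride equivalent released from the acid. No stereocentre is formed. Two selectivities are needed: the regiochemistry of addition to the unsymmetrical aryne, secured by the methoxy group beside the triple bond, whose inductive pull and ring distortion place the developing negative charge on the adjacent carbon so that oxygen enters at the distal carbon (future C8a) and the acyl group ends on C4a next to the 5-methoxy group; and 6-endo rather than 5-exo closure (flavone rather than aurone), which the aprotic medium favours because the conjugate addition is reversible there and the chromone is the more stable product. All phenols of 10 are capped, so the carboxylate is the only nucleophile offered to the aryne, and the excess of 17 covers aryne lost to side reactions.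

Step 13
Reactants: 20 5,7-dimethoxy-2-{4-isopropoxy-3-[7-isopropoxy-2-(4-isopropoxyphenyl)-5-methoxy-4-oxo-4H-chromen-6-yl]phenyl}-4H-chromen-4-one
Product: 21 5-hydroxy-2-{4-hydroxy-3-[5,7-dihydroxy-2-(4-hydroxyphenyl)-4-oxo-4H-chromen-6-yl]phenyl}-7-methoxy-4H-chromen-4-one (7-O-methylrobustaflavone, the target)
Conditions: BCl3 (12 equiv), CH2Cl2, −78 °C to rt; then MeOH, aq. HCl
Reagents that add atoms: none
Why: Lewis-acid ether cleavage in which BCl3 should remove the three secondary isopropyl ethers and, through six-membered boron chelates with the C4 and C4'' carbonyls, the two peri methyl ethers at O5 and O5'', while the unchelated 7-methyl ether is not attacked by BCl3 at or below room temperature.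

**Compound list**

1 | apigenin (5,7-dihydroxy-2-(4-hydroxyphenyl)-4H-chromen-4-one) | O=c1cc(-c2ccc(O)cc2)oc2cc(O)cc(O)c12 | starting material
2 | 5-hydroxy-7-isopropoxy-2-(4-isopropoxyphenyl)-4H-chromen-4-one | CC(C)Oc1ccc(cc1)-c1cc(=O)c2c(O)cc(OC(C)C)cc2o1 | intermediate
3 | 5-hydroxy-6-iodo-7-isopropoxy-2-(4-isopropoxyphenyl)-4H-chromen-4-one | CC(C)Oc1ccc(cc1)-c1cc(=O)c2c(O)c(I)c(OC(C)C)cc2o1 | intermediate
4 | 6-iodo-7-isopropoxy-2-(4-isopropoxyphenyl)-5-methoxy-4H-chromen-4-one | CC(C)Oc1ccc(cc1)-c1cc(=O)c2c(OC)c(I)c(OC(C)C)cc2o1 | intermediate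
5 | 3-bromo-4-hydroxybenzaldehyde | O=Cc1ccc(O)c(Br)c1 | starting material
6 | 3-bromo-4-isopropoxybenzaldehyde | O=Cc1ccc(OC(C)C)c(Br)c1 | intermediate
7 | 4-isopropoxy-3-(4,4,5,5-tetramethyl-1,3,2-dioxaborolan-2-yl)benzaldehyde | O=Cc1ccc(OC(C)C)c(c1)B1OC(C)(C)C(C)(C)O1 | intermediate
8 | 4-isopropoxy-3-[7-isopropoxy-2-(4-isopropoxyphenyl)-5-methoxy-4-oxo-4H-chromen-6-yl]benzaldehyde | O=Cc1ccc(OC(C)C)c(c1)-c1c(OC)c2c(=O)cc(oc2cc1OC(C)C)-c1ccc(OC(C)C)cc1 | intermediate
9 | 6-(5-ethynyl-2-isopropoxyphenyl)-7-isopropoxy-2-(4-isopropoxyphenyl)-5-methoxy-4H-chromen-4-one | C#Cc1ccc(OC(C)C)c(c1)-c1c(OC)c2c(=O)cc(oc2cc1OC(C)C)-c1ccc(OC(C)C)cc1 | intermediate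
10 | 3-{4-isopropoxy-3-[7-isopropoxy-2-(4-isopropoxyphenyl)-5-methoxy-4-oxo-4H-chromen-6-yl]phenyl}prop-2-ynoic acid | OC(=O)C#Cc1ccc(OC(C)C)c(c1)-c1c(OC)c2c(=O)cc(oc2cc1OC(C)C)-c1ccc(OC(C)C)cc1 | intermediate
11 | 3,5-dimethoxyphenol | COc1cc(O)cc(OC)c1 | starting material
12 | 3,5-dimethoxyphenyl N-isopropylcarbamate | COc1cc(OC)cc(OC(=O)NC(C)C)c1 | intermediate
13 | 3,5-dimethoxyphenyl N-isopropyl-N-(trimethylsilyl)carbamate (formed in the flask) | COc1cc(OC)cc(OC(=O)N(C(C)C)[Si](C)(C)C)c1 | intermediate
14 | 3,5-dimethoxy-2-(trimethylsilyl)phenyl N-isopropyl-N-(trimethylsilyl)carbamate (formed in the flask) | COc1cc(OC)c([Si](C)(C)C)c(OC(=O)N(C(C)C)[Si](C)(C)C)c1 | intermediate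
15 | 3,5-dimethoxy-2-(trimethylsilyl)phenyl N-isopropylcarbamate | COc1cc(OC)c([Si](C)(C)C)c(OC(=O)NC(C)C)c1 | intermediate
16 | 3,5-dimethoxy-2-(trimethylsilyl)phenol (formed in the flask as its phenoxide) | COc1cc(OC)c([Si](C)(C)C)c(O)c1 | intermediate
17 | 3,5-dimethoxy-2-(trimethylsilyl)phenyl trifluoromethanesulfonate | COc1cc(OC)c([Si](C)(C)C)c(OS(=O)(=O)C(F)(F)F)c1 | intermediate
18 | 3,5-dimethoxybenzyne (formed in the flask) | COC1=CC(OC)=CC#C1 | intermediate
19 | 1-(2-hydroxy-4,6-dimethoxyphenyl)-3-{4-isopropoxy-3-[7-isopropoxy-2-(4-isopropoxyphenyl)-5-methoxy-4-oxo-4H-chromen-6-yl]phenyl}prop-2-yn-1-one (formed in the flask as its phenoxide) | COc1cc(O)c(C(=O)C#Cc2ccc(OC(C)C)c(c2)-c2c(OC)c3c(=O)cc(oc3cc2OC(C)C)-c2ccc(OC(C)C)cc2)c(OC)c1 | intermediate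
20 | 5,7-dimethoxy-2-{4-isopropoxy-3-[7-isopropoxy-2-(4-isopropoxyphenyl)-5-methoxy-4-oxo-4H-chromen-6-yl]phenyl}-4H-chromen-4-one | COc1cc(OC)c2c(=O)cc(-c3ccc(OC(C)C)c(-c4c(OC)c5c(=O)cc(-c6ccc(OC(C)C)cc6)oc5cc4OC(C)C)c3)oc2c1 | intermediate
21 | 5-hydroxy-2-{4-hydroxy-3-[5,7-dihydroxy-2-(4-hydroxyphenyl)-4-oxo-4H-chromen-6-yl]phenyl}-7-methoxy-4H-chromen-4-one (7-O-methylrobustaflavone) | COc1cc(O)c2c(=O)cc(-c3ccc(O)c(-c4c(O)cc5oc(-c6ccc(O)cc6)cc(=O)c5c4O)c3)oc2c1 | target

**Step count and risks**

Total steps: 13. Longest linear sequence: 8 steps (1, 2, 3, 6, 7, 8, 12, 13, from apigenin).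

Steps most likely to fail:

Step 12. The propiolate may lose CO2 at 125 °C before it meets the aryne, the adduct may stop at the aryl ester without acyl migration, or the aryne may take up the carboxylate the wrong way round. The fallback builds ring C of unit 1 by the chalcone route and sets out from aldehyde 8. Claisen–Schmidt condensation of 8 with commercial 2'-hydroxy-4',6'-dimethoxyacetophenone (KOH, EtOH/THF, rt) should give the (E)-2'-hydroxychalcone F1. Oxidative cyclisation of the 2'-hydroxychalcone F1 with catalytic I2 in DMSO at 120 °C should then return to the route at biflavone 20; steps 7 to 12 are not needed on this path.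

Step 6. Protodeboronation of the ortho-alkoxy boronate may outrun transmetalation at the crowded palladium centre, and the doubly ortho-substituted iodide may be reduced instead of coupled. The fallback is a Negishi coupling and sets out from bromide 6 and iodide 4. Acetalisation of 6 (ethylene glycol, p-TsOH, toluene, Dean–Stark) should give the dioxolane acetal F2. Bromine–lithium exchange (n-BuLi, THF, −78 °C) and transmetalation with ZnCl2 should give the arylzinc chloride F3. Coupling of the arylzinc chloride F3 with 4 (Pd(OAc)2, SPhos, THF, 60 °C) should give the biaryl acetal F4, and aqueous HCl in THF should release the aldehyde and return to the route at 8.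

Step 10. Lithiation may occur in part at C4 between the two methoxy groups, or the aryllithium may undergo anionic Fries migration of the carbamoyl group before it is silylated. The fallback reaches the same triflate by halogenation and retro-Brook rearrangement and sets out from phenol 11. Ortho-bromination (NBS, CH2Cl2, −78 °C) should give 2-bromo-3,5-dimethoxyphenol F5, and O-silylation (HMDS, THF, 70 °C) should give the aryl trimethylsilyl ether F6. Bromine–lithium exchange on the aryl trimethylsilyl ether F6 (n-BuLi, THF, −100 °C) triggers oxygen-to-carbon silyl migration to the lithium phenoxide of 16. Trapping with Tf2O at −100 to −78 °C should return to the route at 17.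

**Further compounds**

F1 | step 12 | (E)-1-(2-hydroxy-4,6-dimethoxyphenyl)-3-{4-isopropoxy-3-[7-isopropoxy-2-(4-isopropoxyphenyl)-5-methoxy-4-oxo-4H-chromen-6-yl]phenyl}prop-2-en-1-one | COc1cc(O)c(C(=O)/C=C/c2ccc(OC(C)C)c(c2)-c2c(OC)c3c(=O)cc(oc3cc2OC(C)C)-c2ccc(OC(C)C)cc2)c(OC)c1
F2 | step 6 | 2-(3-bromo-4-isopropoxyphenyl)-1,3-dioxolane | CC(C)Oc1ccc(cc1Br)C1OCCO1
F3 | step 6 | [5-(1,3-dioxolan-2-yl)-2-isopropoxyphenyl]zinc chloride | CC(C)Oc1ccc(cc1[Zn]Cl)C1OCCO1
F4 | step 6 | 6-[5-(1,3-dioxolan-2-yl)-2-isopropoxyphenyl]-7-isopropoxy-2-(4-isopropoxyphenyl)-5-methoxy-4H-chromen-4-one | CC(C)Oc1ccc(cc1-c1c(OC)c2c(=O)cc(oc2cc1OC(C)C)-c1ccc(OC(C)C)cc1)C1OCCO1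
F5 | step 10 | 2-bromo-3,5-dimethoxyphenol | COc1cc(O)c(Br)c(OC)c1
F6 | step 10 | (2-bromo-3,5-dimethoxyphenoxy)trimethylsilane | COc1cc(O[Si](C)(C)C)c(Br)c(OC)c1
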